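The constants used here were set for the occasion; the result is computed.

At early times isomer of the product can arise from target by no other step, so we count the target left, not the target made.

| setting | birch | larch | elm | ash |
|---|---|---|---|---|
| substrate | 0.020 M | 0.020 M (fed, over 1.60 min) | 0.020 M | 0.020 M |
| partner | 1.00 equiv | 1.00 equiv | 1.00 equiv | 1.00 equiv |
| remark | one stirred flow tank at steady state, fed with the mixture as stated, mean residence time 6.00 min | a stirred flask in which substrate is dosed at a steady rate over 1.60 min without added volume, worked up at 2.0 min | everything together in a closed stirred flask, run for 2.0 min | one stirred flow tank at steady state, fed with the mixture as stated, mean residence time 2.0 min |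
| time |  | 2.0 min | 2.0 min |  |

    partner → second intermediate (k1 = 0.054 s⁻¹)
    target ⇌ isomer of the product (K2 = 3.4, k2 = 0.0037 s⁻¹)
    substrate → open intermediate (k3 = 0.32 s⁻¹)
    open intermediate + second intermediate → target (k4 = 2.0 L mol⁻¹ s⁻¹)
    2 second intermediate → homo product (k5 = 2.5 L mol⁻¹ s⁻¹)

1. the set-up with the highest share of target in all that became target or isomer of the product, at the outlet or at the end ("none" if the first two lie within 2 percentage points) (birch / larch / elm / ash / none)
2. share of target in all that became target or isomer of the product, at the outlet or at the end, birch
3. share of target in all that became target or isomer of the product, at the outlet or at the end, larch
4. share of target in all that became target or isomer of the product, at the outlet or at the end, elm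
5. share of target in all that became target or isomer of the product, at the outlet or at the end, ash

- a doubled species enters its step squared and goes two at a time
- the stated concentrations are those of everything mixed, before any reaction; amounts are the same in each set-up
- the feed brings no volume worth counting
- run time (larch): 2.0 min

You asked for a quick number and guessed that birch, the longer tank, gives away the most target. Here is our reckoning by hand.

1. In a tank at steady state, isomer of the product leaves at c(isomer of the product)/τ and is balanced by the net isomerisation, with forward constant f and equilibrium constant K: c(isomer of the product)/τ = f c(target) − (f/K) c(isomer of the product). No concentration of partner or open intermediate stands in this balance.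

2. With x = fτ, this gives c(isomer of the product)/c(target) = x/(1 + x/K). For birch, x is 1.33 and K is 3.4, so the ratio is 0.957.

3. Our number for birch is 51.1 %. This is the kept share, the fraction of all that became target or isomer of the product still standing as target at the outlet, one over one plus that ratio.

4. A closed flask has no outflow, so its target relaxes towards the share under thermodynamic control, 22.7 %. Target born at the very start of elm keeps 66.2 % at the end. We expect elm above that, since its target is born later, but we do not reckon by hand how far, and we stop there for larch too.

The forecast picks larch, with birch 51.1 %, larch 82 %, elm 74.5 % and ash 71.8 %, on the ground that “dosing makes it form later and therefore younger than in the all-at-once run”. On birch it matches our number; on the flasks it goes further than we did.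

The simulation gives larch as best: birch 51.1 %, larch 80.8 %, elm 75.1 %, ash 71.8 %, with the top two 5.7 percentage points apart against a margin of 2 points. With the homo product step struck out, birch still reads 51.1 %. Ash, at a residence time a third of birch's, has x = 0.444, so its kept share is 71.8 % against 51.1 % for birch, and the simulation reads 71.8 %.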